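Readings and results stem from a simulated flask from invented constants; scatter was added.

At 25 min, when red and green are read, I want to know which of the four asked species holds the most substrate, and how much first product is left in red.

common to all: substrate 0.078 M
- gamma: reagent 0.070 M; run made earlier
- eta: reagent 0.17 M; run made earlier
- red: reagent 0.0624 M; time 25 min
- green: reagent 0.117 M; time 25 min

| run | time / min | first product / % | substrate / % |
|---|---|---|---|
| gamma | 1.33 | 10 | 48 |
| gamma | 4.00 | 15 | 22 |
| gamma | 8.00 | 14 | 11 |
| gamma | 10.0 | 10 | 9 |
| gamma | 15.0 | 9 | 6 |
| gamma | 20.0 | 12 | 4 |
| gamma | 25.0 | 9 | 3 |
| eta | 1.33 | 22 | 13 |
| eta | 4.00 | 21 | 0 |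
| eta | 8.00 | 17 | 1 |
| eta | 10.0 | 21 | 1 |
| eta | 15.0 | 17 | 0 |
| eta | 20.0 | 16 | 1 |
| eta | 25.0 | 16 | 0 |

(readings scatter by 1.5 percentage points)

- which of these holds the largest part of the substrate at the end of red (first product / substrate / other mono adduct / double product)
- which of these holds the largest part of the substrate at the end of green (first product / substrate / other mono adduct / double product)
- how much first product is there at the end of red, in percent of the substrate charged

- the numbers in the tables scatter with a standard deviation of 1.5 percentage points

I fold the charges into one number, E = 0.800 for red, the reagent charged divided by the substrate charged. It is 1.50 for green and 0.897 for gamma. The crossing lies at E = one. If each substrate takes one reagent, then below the crossing reagent is the limiting reagent and a fraction 1 − E of the substrate stays unreacted, while above it a surplus E − 1 is open to a second addition. Red lies below the crossing, with a floor of 20.0% substrate. E does not say which mono adduct leads, so I guess other mono adduct there from gamma, where 88.0% is unseen at the last reading. Green lies above the crossing, with a surplus of 50.0%. That permits double product, but the runs show neither double product nor other mono adduct, so I name double product for green only as a guess.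

Is one number enough? The gamma floor is 10.3%, but the last gamma reading is lower, 3%, a gap of 7.3 points against a scatter of 1.5 points. So I read that some substrate leaves without taking reagent, and E is not enough. For first product in red I take a little under the last gamma reading, 9%.

The forecast gives other mono adduct and 8.5% for red, which agrees with me, but other mono adduct for green, where I differ: “the slow first-product decay suggests otherwise”.

Of the four asked, red gives other mono adduct at 28.0% with 5.71% first product, and green gives double product at 43.7%. Substrate in red is 5.76%, under its floor, and side product there stands at 47.2%.

    first product ⇌ isomer of the product (K = 0.721, k = 0.186 s⁻¹)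
    substrate + first product → side product (k = 0.138 M⁻¹ s⁻¹)
    substrate + reagent → other mono adduct + by-product (k = 0.106 M⁻¹ s⁻¹)
    reagent + first product → double product + by-product (k = 0.00761 M⁻¹ s⁻¹)
    substrate + reagent → first product + by-product (k = 0.0982 M⁻¹ s⁻¹)
    reagent + other mono adduct → double product + by-product (k = 0.0552 M⁻¹ s⁻¹)

The neighbouring flask is red with substrate raised to 0.13 M. Its E is 0.480, so its floor is 52.0%. At the same reading it holds 33% substrate, again under the floor, with reagent at 0%, side product at 43.5% and first product at 0.0549%.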